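**Free catalyst.** Subtract [Q] from the charged [D] before you reckon anything: this is my assumption that each Q takes one D, and the earlier runs do not prove it.

in all of them: Q 6.6 mM

|  | G | D | temperature | remark | time |
|---|---|---|---|---|---|
| south-west | 0.66 M | 5 mol% | 20 °C | run made earlier |  |
| south-east | 1.5 M | 5 mol% | 31 °C | run made earlier |  |
| north-west | 0.80 M | 3.1 mol% | 20 °C | run made earlier |  |
| noon | 0.80 M | 5 mol% | 25 °C |  | 4.0 min |
| summer | 2.5 M | 1.2 mol% | 25 °C |  | 4.0 min |
| dawn | 2.5 M | 5 mol% | 25 °C |  | 4.0 min |
| winter | 0.80 M | 1.2 mol% | 25 °C |  | 4.0 min |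

| run | time / min | X / % |
|---|---|---|
| south-west | 0.333 | 3.9 |
| south-west | 0.500 | 5.8 |
| south-west | 0.667 | 7.8 |
| south-west | 1.00 | 12.5 |
| south-west | 1.50 | 17.4 |
| south-west | 2.50 | 26.9 |
| south-west | 4.00 | 36.0 |
| south-east | 0.333 | 14.6 |
| south-east | 0.500 | 20.9 |
| south-east | 0.667 | 26.3 |
| south-east | 1.00 | 33.0 |
| south-east | 1.50 | 39.4 |
| south-east | 2.50 | 42.6 |
| south-east | 4.00 | 44.1 |
| north-west | 0.333 | 2.5 |
| north-west | 0.667 | 5.3 |
| north-west | 1.00 | 7.9 |
| north-west | 2.00 | 13.8 |
| north-west | 4.00 | 23.1 |

(standard deviation of a reading: 0.3 percentage points)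

- the numbers in the tables scatter by 0.3 percentage points (one standard deviation)

- the flasks put in order of amount of X, in percent of the G charged, best first, at 4.0 min (noon / summer / dawn / winter)
- the amount of X, in percent of the G charged of the flask you put first, at 4.0 min
- the amount of X, in percent of the G charged of the flask you put last, at 4.0 min

**First rung.** Summed over the shared times up to 1.00 min and taken as concentrations, the south-west run holds 1.27 times the X of the north-west run. The charged [D] stand at 1.33 to one, and [D] minus [Q], 26.4 mM against 18.2 mM, stand at 1.45, so the reading lies nearer the charged ratio. These runs therefore do not show Q taking D, and I keep the subtraction as an assumption, on which winter, with 9.60 mM of D charged against 6.6 mM of Q, hangs.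

**Second rung.** Over the next minutes X climbs: the south-east run has half of its last reading by 0.500 min.

**Last rung.** That run then gains 1.5 percentage points in its final 1.50 min, standing at 44.1%. I read this flatness as G used up, partly by a path needing no D. Take the catalytic path as following free D and the other as following [G], with [G] replaced by its mean. Then define the free loading as ([D] − [Q]) over [G], all as charged, and X ends as the share λ/(λ + λs), where λ/λs is a selectivity factor. The south-east run has λ = 4.56%, which gives the split loading, where G would divide equally, λs = 5.78%.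

**My reckoning.** Noon has λ = 4.17% and so 41.9%. Dawn has 4.74% and 45.0%, summer 0.936% and 13.9%, winter 0.375% and 6.09%.

**The forecast.** With the same order as mine but other figures, it gave dawn > noon > summer > winter, from 58% down to 10%, reading “catalyst death rather than equilibrium”.

**The result.** The flasks give noon > dawn > summer > winter: noon 44.9%, dawn 36.9%, summer 14.3%, winter 7.64%.

    J ⇌ D + X (K = 0.960 M, k = 0.125 /s, Ea = 74.0 kJ/mol, ΔH = −9.00 kJ/mol)
    D + Q → L (k = 22.2 /M/s, Ea = 45.0 kJ/mol)
    G + D → J (k = 0.543 /M/s, Ea = 50.0 kJ/mol)
    2 G → Z (k = 0.0110 /M/s, Ea = 55.0 kJ/mol)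
    (constants at 25 °C)

**The neighbour.** My shares part from the flasks at dawn, which stands 8.1 points below my figure while noon stands 3.0 points above it. At 4.00 min, J holds 46.5% of the catalyst in dawn and 28.2% in noon, and λ counts J as free. Now raise noon to 12 mol% of D: λ becomes 11.2%, and λs gives 66.0%. That neighbour flask holds 66.1% of X at 4.00 min.

(Readings and results were generated by integration for an exercise.)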